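## Analysis of the target

- The target is a 3,3''-linked biflavanone: two 5,7-dihydroxy-2-arylchroman-4-one units (rings A, C and B in each) joined by one bond between C3 and C3''. The halves differ only in ring B, which is 4-methoxyphenyl in one and 4-hydroxyphenyl in the other.
- The four stereocentres C2, C3, C3'' and C2'' are contiguous and read (2S,3R,2''S,3''R). Both rings C are 2,3-trans and the two halves have the same sense, so the core has a local twofold axis through the C3–C3'' bond that only the 4'-O-methyl group breaks.
- C3 and C3'' lie α to the C4 ketones and can epimerise. The benzylic C2–O1 bonds lie β to those ketones, so removal of a C3 proton can open ring C (retro-oxa-Michael), and a free para-hydroxyl on ring B opens a second, quinone-methide path to the same damage.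
- The four ring A phenols are acidic and electron-rich, and no reagent would tell a 4'-hydroxyl from a 4'''-hydroxyl at the end, so the methyl/hydroxyl difference must be built in from the start.
- The difficulty is the unsymmetrical, congested C3–C3'' bond between two tertiary carbons, each flanked by a carbinol and a carbonyl carbon; it rules out a dimerisation.
- The strategy rests on rings A: with oxygens on C5, C7 and C8a and the acyl carbon C4 on C4a, each is a 2-acylphloroglucinol, the aromatised form of a chain C8a–C8–C7–C6–C5 with carbonyl groups on C8a, C7 and C5. The bonds C4a–C5 and C4a''–C5'' are made last, with rings C and all four stereocentres already in place.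

## Retrosynthetic reasoning

**19 to 18.** Only the O–CH2 bond of a benzyl ether is cut. The benzyl group is the single protecting group of the route. It distinguishes the hydroxyl of the second ring B from the methyl ether of the first from the outset, and it keeps that position etherified through every basic step, which closes the quinone-methide path to epimerisation at C2''. The forward hydrogenolysis has to leave the two benzylic C–O bonds of rings C alone.

**18 to 17.** The bonds C4a–C5 and C4a''–C5'' are cut, giving the bis(dihydropyranone) 17, in which each future ring A is an open chain C8–C7–C6–C5 on C8a ending in a methyl ester. With O1–C8a and C4–C4a already tied into ring C, the chain has one productive way to fold: closure of C6 onto C4 would bridge ring C and cannot aromatise. The gain is that no phenol is carried, protected or differentiated before the penultimate step, and the stereocentres pass through as spectators. The forward reaction must make C4a, the α-carbon of a vinylogous ester, acylate the ester without removal of the C3 protons.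

**17 to 14 and 15, and 14 to 13.** The bonds C6–C7 and C6''–C7'' are cut, giving diacid 14 and two molecules of potassium methyl malonate 15. The β-keto esters are therefore made last, by a decarboxylative Claisen chain extension under near-neutral conditions, and the most acidic part of 17 never meets strong base or the acid used for ring C. Diacid 14 comes from diol 13 by oxidation of two primary alcohols.

**13 to 11 (through 12).** The bonds O1–C8a and O1''–C8a'' are cut, giving the bis(hydroxy ynone) 11. An alkyne at C4a≡C8a was chosen over a 1,3-dicarbonyl unit on purpose. Each C2 hydroxyl is δ to its own C8a but also γ to the C4 carbonyl of the other half, and a tricarbonyl chain can in addition close on itself between the oxygens on C4 and C7. With an alkyne, only the 6-endo addition of O1 to C8a is irreversible; the five-membered hemiketal with the other carbonyl is a dead end that reopens. The cycloisomerisation touches neither C2 nor C3.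

**11 to 9 and 10.** The bonds C4–C4a and C4''–C4a'' are cut, giving the bis(N-methoxy-N-methylamide) 9 and two molecules of the silylated butynol 10. The amide stops the acetylide after one addition and holds the carbonyl as a chelate until work-up, which also protects the β-hydroxy carbonyl units from retro-aldol cleavage.

**9 to 8 to 7, then 7 to 5 and 6, and 5 to 3 and 4.** Amide 9 comes from bis-imide 8 by exchange of both auxiliaries and 8 from its bis(silyl ether) 7. Compound 7 is cut at C2''–C3'' into aldehyde 6 and mono-adduct 5, and 5 is cut at C2–C3 into aldehyde 4 and the succinyl bis-imide 3. All four stereocentres are set here and nowhere else.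

- Once O1 and C4 are tied into ring C, 2,3-trans means that the C2 oxygen and the C3–C3'' bond are anti in the aldol sense, and the central bond needs the like (R,R) relation. Both follow if each aldol is an auxiliary-controlled anti-aldol from the same enantiomer of the auxiliary.
- A syn-aldol assembly, or one through lactones in which each benzylic oxygen is acylated by the carboxyl carbon of the other half, would fix C3 and C3'' in the opposite sense. That would leave two epimerisations next to the C4 ketones for the end, where removal of a C3 proton is also the first step of ring C opening. C3 and C3'' are therefore set correctly here, and the final base step is only asked not to disturb them.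
- The two aldehydes enter one after the other, which builds in the unsymmetry.

**3 to 1 and 2.** Bis-imide 3 is the double N-acylation product of auxiliary 1 with succinyl chloride 2.

## Alternatives that were turned down

**Alternative 1:** The stereo-array is stored in the cis-fused dilactone A1 (exo,exo-4-(4-methoxyphenyl)-8-(4-benzyloxyphenyl)-3,7-dioxabicyclo[3.3.0]octane-2,6-dione), disconnected at C3''–C2'' and at the lactone bond O1''–C4.

- Forward key step: the lithium enolate of monolactone A2 adds to 6, and the aldolate expels the auxiliary to close the second lactone. A2 is (4S)-4-benzyl-3-{[(2S,3S)-2-(4-methoxyphenyl)-5-oxooxolan-3-yl]carbonyl}-1,3-oxazolidin-2-one, from a syn boron aldol of a succinyl imide with 4 followed by lactonisation.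
- For it: the first aldol is routine; the cis ring fusion guarantees the like relation of C3 and C3''; exo aryl groups are the stable arrangement; the rigid bicycle makes the configuration easy to prove.
- Against it:
  - In A1, C3 and C3'' have the configuration opposite to the target relative to C2 and C2'' (2S,3S,2''S,3''S in flavanone locants). Exo aryl groups on the dilactone are the syn-aldol pattern and become 2,3-cis once rings C are closed, so two epimerisations α to C4 would have to follow, at centres whose enolates can also expel O1.
  - The new bond at C3'' must form cis to the acyl group on C3 of A2, against the usual trans preference of β-substituted lactone enolates. Material drains to A1 only if the aldol is reversible.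
  - In A1 each benzylic oxygen is bonded to the carbonyl of the other half. After opening, that γ-relation persists and competes with closure of ring C.
- Comparison: it is as strong or stronger in its first step and in the ease of checking configuration. The chosen route offers instead the target configuration at all four centres from two aldols of one type, and never lets the benzylic oxygens acylate.

**Alternative 2:** Rings A and C of each half are disconnected together at C8a–C4a and C6–C5. The substrate A3 is a 1,8-diethoxyocta-1,7-diyne-3,6-dione that carries on C4 and C5 the two aryl(4-benzyloxy-2-oxo-2H-pyran-6-yloxy)methyl groups. The product A4 is the 5,5''-di-O-ethyl-7,7'',4'''-tri-O-benzyl ether of the target.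

- Forward key step: on heating, each 2-pyrone acts as diene across its tethered alkynyl ketone; loss of CO2 from the bridged adduct aromatises ring A, and the four-atom tether O1–C2–C3–C4 becomes ring C.
- For it: four bonds and two rings per half form in one neutral, thermal step with no base near C2 or C3; electron demand is matched (dialkoxypyrone against ynone); the 5- and 7-oxygens arrive differentiated. On bond economy of the key step it is stronger than the chosen route.
- Against it:
  - A3 needs a hindered para-alkoxybenzylic secondary alcohol as the 6-alkoxy group of a 2-pyrone. That is a ketene-acetal-like ether with no reliable etherification, and it can ionise at C2.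
  - Acyl ynol ethers hydrate easily, and alkoxyalkynes lose ethylene to give ketenes at the temperatures a pyrone cycloaddition with CO2 extrusion needs.
  - A4 then requires removal of two ethyl ethers beside the 4'-methyl ether, in addition to hydrogenolysis of three benzyl ethers.
- Comparison: the chosen route reaches its precursor 17 by standard reactions, confines the risk to one step and ends with a single deprotection.

**Alternative 3:** The disconnection is at C4–C3 and C4''–C3''; the C3–C3'' bond is an alkyne in the substrate. Substrate A5 is the bis-ether of 1-(4-benzyloxyphenyl)-4-(4-methoxyphenyl)but-2-yne-1,4-diol with two 2-formyl-3,5-bis(benzyloxy)phenyl groups, configured at both carbinol carbons as in the target. The product A6 is the pentabenzyl ether of the target.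

- Forward key step: a thiazolium-derived carbene turns one formyl group into an acyl anion equivalent that adds to the proximal alkyne carbon (6-exo-dig, ring C of the first half), leaving a C3=C3'' enone. The second formyl group then adds to that enone in a Stetter reaction (ring C of the second half).
- For it: rings A are bought; A5 comes in few steps from acetylene, 4, 6 and a phloroglucinaldehyde ether; the cascade type has closer precedent than the key step chosen here. On step economy and precedent it is stronger.
- Against it:
  - C3'' is created in the Stetter step and C3 by protonation of the resulting enolate, with no controlling element beyond the distant C2 and C2'' centres. The 3,3''-configuration would rest on equilibration of two centres α to ketones.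
  - C2 and C2'' sit in aryl propargyl ethers of electron-rich benzylic alcohols, which are hard to make without ionisation and are prone to [3,3] rearrangement to chromenes on heating.
  - 2,4,6-Trioxygenated benzaldehydes are electron-rich and hindered, so carbene addition is slow.
- Comparison: the chosen route is longer, but all four stereocentres are fixed by an auxiliary before any ring is closed, and nothing in it ionises at C2.

Key step: step 9

Remark: flavanone locants are used for all intermediates (C2 to C8a and singly primed ring B positions for the 4-methoxyphenyl half, doubly primed locants for the half that ends as the 4-hydroxyphenyl unit); systematic names of the bipyran and bichromene compounds use a single prime for the second ring.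

## Route

Step 1
Reactants: 1 (S)-4-benzyl-1,3-oxazolidin-2-one (2 equiv); 2 succinyl chloride (butanedioyl dichloride)
Product: 3 1,4-bis[(4S)-4-benzyl-2-oxo-1,3-oxazolidin-3-yl]butane-1,4-dione (succinyl bis-imide)
Conditions: n-BuLi, THF, −78 °C; then 2 (0.5 equiv), −78 → 0 °C
Reagents that add atoms: none
Why: N-acylation of the lithiated oxazolidinone by both acid chloride termini (standard Evans imide formation); the two ends of 3 are equivalent, which makes the order of the later aldols free of any regiochemical question.

Step 2
Reactants: 3 succinyl bis-imide (1.5 equiv); 4 4-methoxybenzaldehyde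
Product: 5 (4S)-4-benzyl-3-[(2R)-4-[(4S)-4-benzyl-2-oxo-1,3-oxazolidin-3-yl]-2-[(S)-(4-methoxyphenyl)(trimethylsilyloxy)methyl]-4-oxobutanoyl]-1,3-oxazolidin-2-one (mono anti-aldol adduct; C2 S and C3 R in flavanone locants)
Conditions: MgCl2 (20 mol %), Et3N, TMSCl, EtOAc, rt; non-acidic work-up, filtration through Et3N-deactivated silica
Reagents that add atoms: chlorotrimethylsilane, C[Si](C)(C)Cl
Why: Evans anti-aldol under MgCl2 catalysis: soft enolisation gives the chelated (Z)-enolate of one imide, which should add to the aldehyde through a boat-like transition state on the face away from the benzyl group of the auxiliary, setting C3 (R) and C2 (S) in the 2,3-anti relation. Silylation of the aldolate by TMSCl turns the catalyst over and keeps O1 from attacking the second imide; the excess of 3 limits double addition.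

Step 3
Reactants: 5 mono anti-aldol adduct; 6 4-(benzyloxy)benzaldehyde
Product: 7 (2R,3R)-1,4-bis[(4S)-4-benzyl-2-oxo-1,3-oxazolidin-3-yl]-2-[(S)-[4-(benzyloxy)phenyl](trimethylsilyloxy)methyl]-3-[(S)-(4-methoxyphenyl)(trimethylsilyloxy)methyl]butane-1,4-dione
Conditions: 6 (1.5 equiv), MgCl2 (30 mol %), NaSbF6 (60 mol %), Et3N, TMSCl, EtOAc, rt → 40 °C
Reagents that add atoms: chlorotrimethylsilane, C[Si](C)(C)Cl
Why: The same MgCl2-catalysed anti-aldol at the remaining methylene; the auxiliary on C4'' should again direct the aldehyde to the enolate face away from its benzyl group and set C3'' (R) and C2'' (S). The α-proton at C3 is held out of conjugation by allylic strain and is not removed, and the silyl ether on O1 blocks lactonisation.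

Step 4
Reactants: 7 bis(silyl ether) bis-imide
Product: 9 (2R,3R)-2-[(S)-[4-(benzyloxy)phenyl](hydroxy)methyl]-3-[(S)-hydroxy(4-methoxyphenyl)methyl]-N1,N4-dimethoxy-N1,N4-dimethylbutanediamide, via diol bis-imide 8 (not isolated)
Conditions: citric acid, MeOH, 0 °C; then crude 8, AlMe3, MeNHOMe·HCl, CH2Cl2, −15 → 0 °C; Rochelle salt work-up
Reagents that add atoms: N,O-dimethylhydroxylamine hydrochloride, CNOC.Cl
Why: Mild methanolysis frees both hydroxyls, and the aluminium amide Me(Cl)AlN(OMe)Me then exchanges each auxiliary for the Weinreb amide by delivery from the aluminium alkoxide of the neighbouring hydroxyl (standard transamination of aldol adducts). Any lactone formed in passing is opened by the same reagent, and auxiliary 1 is recovered.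

Step 5
Reactants: 9 bis(Weinreb amide) diol; 10 tert-butyl(but-3-yn-1-yloxy)dimethylsilane
Product: 11 (6R,7R)-6-[(S)-[4-(benzyloxy)phenyl](hydroxy)methyl]-1,12-bis[(tert-butyldimethylsilyl)oxy]-7-[(S)-hydroxy(4-methoxyphenyl)methyl]dodeca-3,9-diyne-5,8-dione
Conditions: 10 (7 equiv), n-BuLi (6.5 equiv), THF, −78 °C; then 9, −78 → −20 °C; AcOH/aq. NH4Cl at −78 °C
Reagents that add atoms: none
Why: Weinreb ketone synthesis with LiC≡CCH2CH2OTBS: two equivalents are spent on the hydroxyls, and the chelated tetrahedral adducts stop further addition and prevent retro-aldol cleavage until the cold quench. The amide α-protons at C3 and C3'' are too weakly acidic for the acetylide, so the stereocentres are kept.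

Step 6
Reactants: 11 bis(hydroxy ynone)
Product: 13 (2S,2'S,3R,3'R)-2'-[4-(benzyloxy)phenyl]-6,6'-bis(2-hydroxyethyl)-2-(4-methoxyphenyl)-2,2',3,3'-tetrahydro-4H,4'H-[3,3'-bipyran]-4,4'-dione, via bis-TBS bis(dihydropyranone) 12 (not isolated)
Conditions: Ph3PAuCl (5 mol %), AgOTf (5 mol %), CH2Cl2, rt; then CSA (cat.), MeOH, 0 °C → rt
Reagents that add atoms: none
Why: Cycloisomerisation of β-hydroxy ynones to 2,3-dihydro-4H-pyran-4-ones by cationic monovalent gold (6-endo-dig addition of O1 to C8a and of O1'' to C8a''). The five-membered hemiketal that each hydroxyl can form with the carbonyl of the other half is reversible and leads nowhere, so both rings C close in the required sense without touching C2 or C3; acidic methanol then removes the two primary silyl ethers.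

Step 7
Reactants: 13 bis(hydroxyethyl) bis(dihydropyranone)
Product: 14 2,2'-[(2S,2'S,3R,3'R)-2'-[4-(benzyloxy)phenyl]-2-(4-methoxyphenyl)-4,4'-dioxo-2,2',3,3'-tetrahydro-4H,4'H-[3,3'-bipyran]-6,6'-diyl]diacetic acid
Conditions: TEMPO (20 mol %), PhI(OAc)2 (4.5 equiv), MeCN/H2O (1:1), rt
Reagents that add atoms: water, O
Why: Oxoammonium-mediated oxidation of the two primary alcohols through the aldehyde hydrates to the carboxylic acids; the medium is neutral and leaves the vinylogous esters, the aryl ethers and the C3 centres alone.

Step 8
Reactants: 14 diacid; 15 potassium 3-methoxy-3-oxopropanoate (potassium methyl malonate)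
Product: 17 dimethyl 4,4'-[(2S,2'S,3R,3'R)-2'-[4-(benzyloxy)phenyl]-2-(4-methoxyphenyl)-4,4'-dioxo-2,2',3,3'-tetrahydro-4H,4'H-[3,3'-bipyran]-6,6'-diyl]bis(3-oxobutanoate), via bis(acyl imidazolide) 16 (not isolated)
Conditions: 1,1'-carbonyldiimidazole (2.4 equiv), THF, rt; then 15 (4 equiv), MgCl2 (4 equiv), Et3N, THF, rt; aq. citric acid
Reagents that add atoms: 1,1'-carbonyldiimidazole, O=C(n1ccnc1)n1ccnc1 (its imidazolyl groups stay in 16 only)
Why: Masamune–Brooks chain extension: the acyl imidazolides C-acylate the Mg enolate of the malonate half ester, and the adducts lose CO2 on acidic work-up to give the two β-keto esters. The conditions are close to neutral, so the C3 protons are not removed.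

Step 9
Reactants: 17 bis[6-(4-methoxy-2,4-dioxobutyl)dihydropyranone]
Product: 18 (2S,2'S,3R,3'R)-2'-[4-(benzyloxy)phenyl]-5,5',7,7'-tetrahydroxy-2-(4-methoxyphenyl)-2,2',3,3'-tetrahydro-4H,4'H-[3,3'-bichromene]-4,4'-dione (4'''-O-benzyl ether of the target)
Conditions: Mg(OMe)2 (8 equiv), MeOH, 65 °C; then 1 M HCl, 0 °C
Reagents that add atoms: none
Why: Proposed new method: Mg(OMe)2 removes a proton from C8, the methylene between the C7 ketone and the vinylogous ester; the resulting dienolate carries charge on C4a, which attacks the chelated ester carbonyl C5 and expels methoxide, and the 2-acylcyclohexane-1,3,5-trione so formed tautomerises to the 5,7-dihydroxybenzene ring, the same sequence running in the second half. The closest known reaction type is the magnesium alkoxide Claisen (Dieckmann-type) cyclisation of 3,5,7-triketo esters and of 6-(2-oxoalkyl)-4-hydroxy-2-pyrones to acylphloroglucinols, which has not been run with the C4 carbonyl and O1 already locked in a dihydropyranone. Each ring A closes in the 6-(enolexo)-exo-trig mode (bond C4a–C5, ester oxygen outside the new ring). No stereocentre is created: C2 and C2'' are not touched, and C3 and C3'' already have the 2,3-trans arrangement, which is also the more stable one, so that any enolisation there returns the same isomer. The step needs C-acylation at C4a to win over the aldol mode (C6 onto C4), over reverse Claisen cleavage at C7 and over base-induced opening of ring C at C2. The aldol mode cannot aromatise, because C4, C4a and C8a already belong to ring C and the new ring would bridge it, so it stays reversible; the divalent magnesium holds the β-keto ester as a chelate and keeps the medium weakly basic; and the C3 protons, whose removal is what opens ring C, are far less acidic than the C6 and C8 protons that take up the base.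

Step 10
Reactants: 18 4'''-O-benzyl ether of the target
Product: 19 (2S,2'S,3R,3'R)-5,5',7,7'-tetrahydroxy-2'-(4-hydroxyphenyl)-2-(4-methoxyphenyl)-2,2',3,3'-tetrahydro-4H,4'H-[3,3'-bichromene]-4,4'-dione (target; 2S,3R,2''S,3''R in flavanone locants)
Conditions: H2 (1 atm), 10% Pd/C, EtOAc/MeOH, rt
Reagents that add atoms: none
Why: Hydrogenolysis of the one benzyl aryl ether under neutral conditions, under which flavanone carbonyl groups and the methyl ether are normally retained; the stereocentres are not involved.

## Compound list

1 | (S)-4-benzyl-1,3-oxazolidin-2-one | O=C1N[C@@H](Cc2ccccc2)CO1 | starting material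
2 | succinyl chloride (butanedioyl dichloride) | ClC(=O)CCC(=O)Cl | starting material
3 | 1,4-bis[(4S)-4-benzyl-2-oxo-1,3-oxazolidin-3-yl]butane-1,4-dione | O=C(CCC(=O)N1[C@@H](Cc2ccccc2)COC1=O)N1[C@@H](Cc2ccccc2)COC1=O | intermediate
4 | 4-methoxybenzaldehyde | COc1ccc(C=O)cc1 | starting material
5 | (4S)-4-benzyl-3-[(2R)-4-[(4S)-4-benzyl-2-oxo-1,3-oxazolidin-3-yl]-2-[(S)-(4-methoxyphenyl)(trimethylsilyloxy)methyl]-4-oxobutanoyl]-1,3-oxazolidin-2-one | COc1ccc(cc1)[C@@H](O[Si](C)(C)C)[C@H](C(=O)N1[C@@H](Cc2ccccc2)COC1=O)CC(=O)N1[C@@H](Cc2ccccc2)COC1=O | intermediate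
6 | 4-(benzyloxy)benzaldehyde | O=Cc1ccc(OCc2ccccc2)cc1 | starting material
7 | (2R,3R)-1,4-bis[(4S)-4-benzyl-2-oxo-1,3-oxazolidin-3-yl]-2-[(S)-[4-(benzyloxy)phenyl](trimethylsilyloxy)methyl]-3-[(S)-(4-methoxyphenyl)(trimethylsilyloxy)methyl]butane-1,4-dione | COc1ccc(cc1)[C@@H](O[Si](C)(C)C)[C@H](C(=O)N1[C@@H](Cc2ccccc2)COC1=O)[C@@H](C(=O)N1[C@@H](Cc2ccccc2)COC1=O)[C@H](O[Si](C)(C)C)c1ccc(OCc2ccccc2)cc1 | intermediate
8 | (2R,3R)-1,4-bis[(4S)-4-benzyl-2-oxo-1,3-oxazolidin-3-yl]-2-[(S)-[4-(benzyloxy)phenyl](hydroxy)methyl]-3-[(S)-hydroxy(4-methoxyphenyl)methyl]butane-1,4-dione | COc1ccc(cc1)[C@@H](O)[C@H](C(=O)N1[C@@H](Cc2ccccc2)COC1=O)[C@@H](C(=O)N1[C@@H](Cc2ccccc2)COC1=O)[C@H](O)c1ccc(OCc2ccccc2)cc1 | intermediate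
9 | (2R,3R)-2-[(S)-[4-(benzyloxy)phenyl](hydroxy)methyl]-3-[(S)-hydroxy(4-methoxyphenyl)methyl]-N1,N4-dimethoxy-N1,N4-dimethylbutanediamide | COc1ccc(cc1)[C@@H](O)[C@H](C(=O)N(C)OC)[C@@H](C(=O)N(C)OC)[C@H](O)c1ccc(OCc2ccccc2)cc1 | intermediate
10 | tert-butyl(but-3-yn-1-yloxy)dimethylsilane | C#CCCO[Si](C)(C)C(C)(C)C | starting material
11 | (6R,7R)-6-[(S)-[4-(benzyloxy)phenyl](hydroxy)methyl]-1,12-bis[(tert-butyldimethylsilyl)oxy]-7-[(S)-hydroxy(4-methoxyphenyl)methyl]dodeca-3,9-diyne-5,8-dione | COc1ccc(cc1)[C@@H](O)[C@H](C(=O)C#CCCO[Si](C)(C)C(C)(C)C)[C@@H](C(=O)C#CCCO[Si](C)(C)C(C)(C)C)[C@H](O)c1ccc(OCc2ccccc2)cc1 | intermediate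
12 | (2S,2'S,3R,3'R)-2'-[4-(benzyloxy)phenyl]-6,6'-bis{2-[(tert-butyldimethylsilyl)oxy]ethyl}-2-(4-methoxyphenyl)-2,2',3,3'-tetrahydro-4H,4'H-[3,3'-bipyran]-4,4'-dione | COc1ccc([C@H]2OC(CCO[Si](C)(C)C(C)(C)C)=CC(=O)[C@@H]2[C@H]2C(=O)C=C(CCO[Si](C)(C)C(C)(C)C)O[C@@H]2c2ccc(OCc3ccccc3)cc2)cc1 | intermediate
13 | (2S,2'S,3R,3'R)-2'-[4-(benzyloxy)phenyl]-6,6'-bis(2-hydroxyethyl)-2-(4-methoxyphenyl)-2,2',3,3'-tetrahydro-4H,4'H-[3,3'-bipyran]-4,4'-dione | COc1ccc([C@H]2OC(CCO)=CC(=O)[C@@H]2[C@H]2C(=O)C=C(CCO)O[C@@H]2c2ccc(OCc3ccccc3)cc2)cc1 | intermediate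
14 | 2,2'-[(2S,2'S,3R,3'R)-2'-[4-(benzyloxy)phenyl]-2-(4-methoxyphenyl)-4,4'-dioxo-2,2',3,3'-tetrahydro-4H,4'H-[3,3'-bipyran]-6,6'-diyl]diacetic acid | COc1ccc([C@H]2OC(CC(=O)O)=CC(=O)[C@@H]2[C@H]2C(=O)C=C(CC(=O)O)O[C@@H]2c2ccc(OCc3ccccc3)cc2)cc1 | intermediate
15 | potassium 3-methoxy-3-oxopropanoate (potassium methyl malonate) | [K+].[O-]C(=O)CC(=O)OC | starting material
16 | (2S,2'S,3R,3'R)-2'-[4-(benzyloxy)phenyl]-6,6'-bis[2-(1H-imidazol-1-yl)-2-oxoethyl]-2-(4-methoxyphenyl)-2,2',3,3'-tetrahydro-4H,4'H-[3,3'-bipyran]-4,4'-dione | COc1ccc([C@H]2OC(CC(=O)n3ccnc3)=CC(=O)[C@@H]2[C@H]2C(=O)C=C(CC(=O)n3ccnc3)O[C@@H]2c2ccc(OCc3ccccc3)cc2)cc1 | intermediate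
17 | dimethyl 4,4'-[(2S,2'S,3R,3'R)-2'-[4-(benzyloxy)phenyl]-2-(4-methoxyphenyl)-4,4'-dioxo-2,2',3,3'-tetrahydro-4H,4'H-[3,3'-bipyran]-6,6'-diyl]bis(3-oxobutanoate) | COc1ccc([C@H]2OC(CC(=O)CC(=O)OC)=CC(=O)[C@@H]2[C@H]2C(=O)C=C(CC(=O)CC(=O)OC)O[C@@H]2c2ccc(OCc3ccccc3)cc2)cc1 | intermediate
18 | (2S,2'S,3R,3'R)-2'-[4-(benzyloxy)phenyl]-5,5',7,7'-tetrahydroxy-2-(4-methoxyphenyl)-2,2',3,3'-tetrahydro-4H,4'H-[3,3'-bichromene]-4,4'-dione | COc1ccc([C@H]2Oc3cc(O)cc(O)c3C(=O)[C@@H]2[C@H]2C(=O)c3c(O)cc(O)cc3O[C@@H]2c2ccc(OCc3ccccc3)cc2)cc1 | intermediate
19 | (2S,2'S,3R,3'R)-5,5',7,7'-tetrahydroxy-2'-(4-hydroxyphenyl)-2-(4-methoxyphenyl)-2,2',3,3'-tetrahydro-4H,4'H-[3,3'-bichromene]-4,4'-dione | COc1ccc([C@H]2Oc3cc(O)cc(O)c3C(=O)[C@@H]2[C@H]2C(=O)c3c(O)cc(O)cc3O[C@@H]2c2ccc(O)cc2)cc1 | target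

## Step count and least certain steps

Total step count: 10. Longest linear sequence: 10 steps (from 1 and 2 to 19).

**Step 9 (key step).** Ring C may open under the base, either by loss of O1 from C2 after removal of a C3 proton or by conjugate addition of methoxide at C8a. The β-keto ester may also be cleaved by reverse Claisen reaction. Either could outrun the C-acylation, because C4a is only the α-carbon of a vinylogous ester and the ester is largely held as its enolate.

The fallback uses known chemistry, gives up the de novo construction of rings A and sets out from 9. Compound 9 is treated with an excess of the aryllithium made by bromine–lithium exchange (n-BuLi, THF, −78 °C) from 1,5-bis(benzyloxy)-2-bromo-3-fluorobenzene F1, itself from 5-fluororesorcinol by O-benzylation and bromination. This should give (2R,3R)-1,4-bis[2,4-bis(benzyloxy)-6-fluorophenyl]-2-[(S)-[4-(benzyloxy)phenyl](hydroxy)methyl]-3-[(S)-hydroxy(4-methoxyphenyl)methyl]butane-1,4-dione F2. K2CO3 in DMF then closes both rings C by intramolecular nucleophilic aromatic substitution of fluoride by the C2 and C2'' alkoxides. The ortho carbonyl activates the ring, and both carbinol carbons are retained. The product is the pentabenzyl ether of the target F3 (identical with A6). Hydrogenolysis of all five benzyl ethers (H2, Pd/C) returns to the route at 19.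

**Step 3.** Soft enolisation of the β-branched methylene of 5 may be slow, and the neighbouring stereocentres or chelation of the magnesium by the second imide may erode the facial selectivity. Retro-aldol equilibration before silylation would add to this.

The fallback sets out from 5 and replaces catalytic soft enolisation by a stoichiometric, preformed boron enolate and an externally activated aldehyde. Compound 5 is enolised with Bu2BOTf and i-Pr2NEt in CH2Cl2 and added at −78 °C to 6 precomplexed with Et2AlCl. The open transition state (Heathcock variant of the Evans aldol) should give the same anti adduct, isolated as the mono(trimethylsilyl ether) with a free C2'' hydroxyl F4. Citric acid in MeOH converts F4 into 8, where the route is rejoined.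

**Step 8.** The activated (4-oxodihydropyran-6-yl)acetic acid units are vinylogous malonic half acids. They may lose CO2, or eliminate to ketenes from the acyl imidazolides, before the malonate is acylated.

The fallback sets out from 13 and avoids the acid oxidation level. Dess–Martin periodinane should oxidise 13 only as far as 2,2'-[(2S,2'S,3R,3'R)-2'-[4-(benzyloxy)phenyl]-2-(4-methoxyphenyl)-4,4'-dioxo-2,2',3,3'-tetrahydro-4H,4'H-[3,3'-bipyran]-6,6'-diyl]diacetaldehyde F5. A Roskamp homologation with methyl diazoacetate and catalytic SnCl2 then inserts the CHCO2Me unit into each formyl C–H bond and returns to the route at 17.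

**Step 10.** Hydrogenolytic opening of the benzylic C2–O1 and C2''–O1'' bonds of rings C, to dihydrochalcone-type products, may compete with O-debenzylation, since both are benzylic C–O cleavages on palladium.

The fallback sets out from 18 and changes the bond-breaking mode from reductive to Lewis acidic. BCl3 with pentamethylbenzene as benzyl cation scavenger in CH2Cl2 at −78 °C should remove the benzyl group and leave the 4'-methyl ether, which needs higher temperatures. It leads directly to 19 and makes no new compound.

## Further compounds

F1 | step 9 | 1,5-bis(benzyloxy)-2-bromo-3-fluorobenzene | Fc1cc(OCc2ccccc2)cc(OCc2ccccc2)c1Br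
F2 | step 9 | (2R,3R)-1,4-bis[2,4-bis(benzyloxy)-6-fluorophenyl]-2-[(S)-[4-(benzyloxy)phenyl](hydroxy)methyl]-3-[(S)-hydroxy(4-methoxyphenyl)methyl]butane-1,4-dione | COc1ccc(cc1)[C@@H](O)[C@H](C(=O)c1c(F)cc(OCc2ccccc2)cc1OCc1ccccc1)[C@@H](C(=O)c1c(F)cc(OCc2ccccc2)cc1OCc1ccccc1)[C@H](O)c1ccc(OCc2ccccc2)cc1
F3 | step 9 | pentabenzyl ether of the target (5,7,5'',7'',4'''-penta-O-benzyl) | COc1ccc([C@H]2Oc3cc(OCc4ccccc4)cc(OCc4ccccc4)c3C(=O)[C@@H]2[C@H]2C(=O)c3c(OCc4ccccc4)cc(OCc4ccccc4)cc3O[C@@H]2c2ccc(OCc3ccccc3)cc2)cc1
F4 | step 3 | (2R,3R)-1,4-bis[(4S)-4-benzyl-2-oxo-1,3-oxazolidin-3-yl]-2-[(S)-[4-(benzyloxy)phenyl](hydroxy)methyl]-3-[(S)-(4-methoxyphenyl)(trimethylsilyloxy)methyl]butane-1,4-dione | COc1ccc(cc1)[C@@H](O[Si](C)(C)C)[C@H](C(=O)N1[C@@H](Cc2ccccc2)COC1=O)[C@@H](C(=O)N1[C@@H](Cc2ccccc2)COC1=O)[C@H](O)c1ccc(OCc2ccccc2)cc1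
F5 | step 8 | 2,2'-[(2S,2'S,3R,3'R)-2'-[4-(benzyloxy)phenyl]-2-(4-methoxyphenyl)-4,4'-dioxo-2,2',3,3'-tetrahydro-4H,4'H-[3,3'-bipyran]-6,6'-diyl]diacetaldehyde | COc1ccc([C@H]2OC(CC=O)=CC(=O)[C@@H]2[C@H]2C(=O)C=C(CC=O)O[C@@H]2c2ccc(OCc3ccccc3)cc2)cc1
F0 | step 10 | none | none
A1 | alternative 1 | exo,exo-4-(4-methoxyphenyl)-8-(4-benzyloxyphenyl)-3,7-dioxabicyclo[3.3.0]octane-2,6-dione | COc1ccc([C@H]2OC(=O)[C@H]3[C@@H]2C(=O)O[C@@H]3c2ccc(OCc3ccccc3)cc2)cc1
A2 | alternative 1 | (4S)-4-benzyl-3-{[(2S,3S)-2-(4-methoxyphenyl)-5-oxooxolan-3-yl]carbonyl}-1,3-oxazolidin-2-one | COc1ccc([C@H]2OC(=O)C[C@@H]2C(=O)N2[C@@H](Cc3ccccc3)COC2=O)cc1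
A3 | alternative 2 | 1,8-diethoxyocta-1,7-diyne-3,6-dione carrying on C4 the (4-methoxyphenyl)(4-benzyloxy-2-oxo-2H-pyran-6-yloxy)methyl group and on C5 the (4-benzyloxyphenyl)(4-benzyloxy-2-oxo-2H-pyran-6-yloxy)methyl group | COc1ccc(cc1)[C@@H](Oc1cc(OCc2ccccc2)cc(=O)o1)[C@H](C(=O)C#COCC)[C@@H](C(=O)C#COCC)[C@H](Oc1cc(OCc2ccccc2)cc(=O)o1)c1ccc(OCc2ccccc2)cc1
A4 | alternative 2 | 5,5''-di-O-ethyl-7,7'',4'''-tri-O-benzyl ether of the target | COc1ccc([C@H]2Oc3cc(OCc4ccccc4)cc(OCC)c3C(=O)[C@@H]2[C@H]2C(=O)c3c(OCC)cc(OCc4ccccc4)cc3O[C@@H]2c2ccc(OCc3ccccc3)cc2)cc1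
A5 | alternative 3 | bis[2-formyl-3,5-bis(benzyloxy)phenyl] ether of 1-(4-benzyloxyphenyl)-4-(4-methoxyphenyl)but-2-yne-1,4-diol | COc1ccc(cc1)[C@@H](Oc1cc(OCc2ccccc2)cc(OCc2ccccc2)c1C=O)C#C[C@H](Oc1cc(OCc2ccccc2)cc(OCc2ccccc2)c1C=O)c1ccc(OCc2ccccc2)cc1
A6 | alternative 3 | pentabenzyl ether of the target | COc1ccc([C@H]2Oc3cc(OCc4ccccc4)cc(OCc4ccccc4)c3C(=O)[C@@H]2[C@H]2C(=O)c3c(OCc4ccccc4)cc(OCc4ccccc4)cc3O[C@@H]2c2ccc(OCc3ccccc3)cc2)cc1
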